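The central C15=C15′ ethene is flanked on both sides by a methyl-bearing E alkene (C13=C14 and C13′=C14′), so the chain is cut on both sides of its centre. This traces it back to a two-carbon dihalide and two terminal alkynes, one on each end-ring fragment. In one pot, zirconium-catalysed methylalumination of each alkyne and two successive palladium/zinc couplings form C13–CH3, C13′–CH3, C14–C15 and C14′–C15′. This joins the 3-silyloxy-7,8-didehydro cyclohexene ring (ring A) to the trans-5′,6′-dihydroxy cyclohexane ring (ring B) without closing a ring or creating a stereocentre. The precursors are the C1–C14 dienediyne, the C1′–C14′ trienyne diol and (E)-1-bromo-2-iodoethene.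

Key step: step 16

Remark: the Why lines use carotenoid numbering (unprimed atoms on ring A, primed on ring B). The target is (3R,5′R,6′R)-7,8-didehydro-5′,6′-dihydro-β,β-carotene-3,5′,6′-triol, with a trans 5′,6′-diol.

Assumption: in the acid hydrolysis of step 9, water enters at C5′ with inversion while C6′ keeps its configuration. This is why the (R,R)-tartrate, L-(+)-diethyl tartrate, is chosen in step 8.

All polyene intermediates should be handled under argon with exclusion of light.

Step 1
Reactants: 1 (4R,6R)-4-hydroxy-2,2,6-trimethylcyclohexan-1-one (actinol)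
Product: 2 (4R,6R)-4-[tert-butyl(dimethyl)silyl]oxy-2,2,6-trimethylcyclohexan-1-one
Conditions: TBSCl, imidazole, DMF, 23 °C
Reagents that add atoms: tert-butyldimethylsilyl chloride, CC(C)(C)[Si](C)(C)Cl
Why: Imidazole-promoted O-silylation (silyl ether protection) of the only hydroxyl masks the future C3–OH for the enolate and organometallic steps and touches neither stereocentre.

Step 2
Reactants: 2 (4R,6R)-4-[tert-butyl(dimethyl)silyl]oxy-2,2,6-trimethylcyclohexan-1-one
Product: 4 (4R)-4-[tert-butyl(dimethyl)silyl]oxy-2,6,6-trimethylcyclohex-1-en-1-yl trifluoromethanesulfonate, via lithium enolate 3 (not isolated)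
Conditions: LiN(iPr)2, THF, −78 → 0 °C; PhNTf2, 0 → 23 °C
Reagents that add atoms: N-phenylbis(trifluoromethanesulfonimide), O=S(=O)(N(c1ccccc1)S(=O)(=O)C(F)(F)F)C(F)(F)F
Why: Enol triflate formation should be regiochemically unambiguous because the future C5 carries the only α-hydrogen (the future C1 is quaternary), so one tetrasubstituted enolate forms and is O-sulfonylated; the methyl-bearing stereocentre is erased on purpose and the silyloxy-bearing one is untouched.

Step 3
Reactants: 4 (4R)-4-[tert-butyl(dimethyl)silyl]oxy-2,6,6-trimethylcyclohex-1-en-1-yl trifluoromethanesulfonate; 5 (2E)-3-methylpent-2-en-4-yn-1-ol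
Product: 6 (2E)-5-[(4R)-4-[tert-butyl(dimethyl)silyl]oxy-2,6,6-trimethylcyclohex-1-en-1-yl]-3-methylpent-2-en-4-yn-1-ol
Conditions: Pd(PPh3)4 (5 mol%), CuI (10 mol%), iPr2NH, THF, 23 °C
Reagents that add atoms: none
Why: Sonogashira coupling of the alkenyl triflate with the terminal alkyne forms C6–C7 and carries the E-configured C9=C10 alkene of 5 over unchanged, the free primary alcohol and the silyl ether being inert to the palladium/copper/amine system.

Step 4
Reactants: 6 (2E)-5-[(4R)-4-[tert-butyl(dimethyl)silyl]oxy-2,6,6-trimethylcyclohex-1-en-1-yl]-3-methylpent-2-en-4-yn-1-ol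
Product: 7 (2E)-5-[(4R)-4-[tert-butyl(dimethyl)silyl]oxy-2,6,6-trimethylcyclohex-1-en-1-yl]-3-methylpent-2-en-4-ynal
Conditions: MnO2, CH2Cl2, 23 °C
Reagents that add atoms: none
Why: Heterogeneous MnO2 oxidation is selective for allylic alcohols and is neutral, so the C11 aldehyde should form without isomerising C9=C10 or cleaving the silyl ether.

Step 5
Reactants: 7 (2E)-5-[(4R)-4-[tert-butyl(dimethyl)silyl]oxy-2,6,6-trimethylcyclohex-1-en-1-yl]-3-methylpent-2-en-4-ynal
Product: 8 tert-butyl{[(1R)-4-[(3E,5E)-6-iodo-3-methylhexa-3,5-dien-1-yn-1-yl]-3,5,5-trimethylcyclohex-3-en-1-yl]oxy}dimethylsilane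
Conditions: CrCl2 (8 equiv), CHI3 (3 equiv), THF, 0 °C, dark
Reagents that add atoms: iodoform, IC(I)I
Why: Takai iodoolefination (addition of the geminal dichromium species made from CHI3 and divalent chromium, then elimination) should give the E-configured C11=C12 vinyl iodide under non-basic conditions that leave the internal alkyne and the silyl ether alone.

Step 6
Reactants: 8 tert-butyl{[(1R)-4-[(3E,5E)-6-iodo-3-methylhexa-3,5-dien-1-yn-1-yl]-3,5,5-trimethylcyclohex-3-en-1-yl]oxy}dimethylsilane
Product: 9 tert-butyldimethyl{[(1R)-3,5,5-trimethyl-4-[(3E,5E)-3-methylocta-3,5-diene-1,7-diyn-1-yl]cyclohex-3-en-1-yl]oxy}silane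
Conditions: HC≡CMgBr (3 equiv), ZnBr2 (3 equiv), THF, 0 °C; then 8, Pd(PPh3)4 (5 mol%), 23 °C
Reagents that add atoms: ethynylmagnesium bromide, C#C[Mg]Br
Why: Negishi alkynylation of the alkenyl iodide with ethynylzinc bromide forms C12–C13 with retention of the C11=C12 geometry and gives the terminal C13≡C14 alkyne directly, with no silyl protection and removal on the alkyne.

Step 7
Reactants: 10 β-cyclocitral (2,6,6-trimethylcyclohex-1-ene-1-carbaldehyde)
Product: 11 β-cyclogeraniol ((2,6,6-trimethylcyclohex-1-en-1-yl)methanol)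
Conditions: NaBH4, MeOH, 0 °C
Reagents that add atoms: none
Why: Borohydride 1,2-reduction of the hindered conjugated aldehyde gives the allylic alcohol that the titanium catalyst of the next step needs as its anchoring group; no stereocentre is formed.

Step 8
Reactants: 11 β-cyclogeraniol
Product: 12 [(1S,6S)-2,2,6-trimethyl-7-oxabicyclo[4.1.0]heptan-1-yl]methanol
Conditions: Ti(OiPr)4 (20 mol%), L-(+)-diethyl tartrate (24 mol%), tBuOOH (decane), 4 Å MS, CH2Cl2, −20 °C
Reagents that add atoms: tert-butyl hydroperoxide, CC(C)(C)OO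
Why: Sharpless asymmetric epoxidation: the titanium complex of diethyl (2R,3R)-tartrate binds the allylic alcohol and should deliver the peroxide oxygen to the face of the tetrasubstituted C5′=C6′ alkene that gives the S configuration at the carbinol-bearing epoxide carbon, so C5′ and C6′ are set together by the reagent.

Step 9
Reactants: 12 [(1S,6S)-2,2,6-trimethyl-7-oxabicyclo[4.1.0]heptan-1-yl]methanol
Product: 13 (1S,2R)-1-(hydroxymethyl)-2,6,6-trimethylcyclohexane-1,2-diol
Conditions: HClO4 (5 mol%), THF/H2O, 0 → 23 °C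
Reagents that add atoms: water, O
Why: Acid-catalysed anti hydrolysis of the epoxide: water should attack C5′, which carries positive charge better and is less screened than C6′ (neopentylic and next to the electron-withdrawing CH2OH), so C5′ is inverted, C6′ keeps the configuration from step 8, and the trans-diol results.

Step 10
Reactants: 13 (1S,2R)-1-(hydroxymethyl)-2,6,6-trimethylcyclohexane-1,2-diol
Product: 14 (1R,2R)-1,2-dihydroxy-2,6,6-trimethylcyclohexane-1-carbaldehyde
Conditions: SO3·pyridine, DMSO, Et3N, CH2Cl2, 0 °C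
Reagents that add atoms: none
Why: Parikh–Doering (activated-DMSO) oxidation converts only the primary alcohol, since the tertiary hydroxyls have no carbinol hydrogen, and it does not cleave 1,2-diols; both stereocentres are fully substituted and cannot epimerise.

Step 11
Reactants: 14 (1R,2R)-1,2-dihydroxy-2,6,6-trimethylcyclohexane-1-carbaldehyde; 15 triethyl 3-methyl-4-phosphonocrotonate
Product: 17 ethyl (2E,4E)-5-[(1R,2R)-1,2-dihydroxy-2,6,6-trimethylcyclohexyl]-3-methylpenta-2,4-dienoate, via lithiated phosphonate 16 (not isolated)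
Conditions: 15 (3 equiv), LiN(SiMe3)2 (2.9 equiv), THF/DMPU, −78 °C; then 14, −78 → 0 °C
Reagents that add atoms: none
Why: Horner–Wadsworth–Emmons olefination with the stabilised vinylogous phosphonoacetate anion should form C7′=C8′ with E geometry and bring in the E-configured C9′=C10′ ester unit; the anion is preformed with a slight deficit of base so that no free amide meets the α-hydroxy aldehyde, and any 9′Z isomer should be removable by chromatography.

Step 12
Reactants: 17 ethyl (2E,4E)-5-[(1R,2R)-1,2-dihydroxy-2,6,6-trimethylcyclohexyl]-3-methylpenta-2,4-dienoate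
Product: 18 (1R,2R)-1-[(1E,3E)-5-hydroxy-3-methylpenta-1,3-dien-1-yl]-2,6,6-trimethylcyclohexane-1,2-diol
Conditions: iBu2AlH (5 equiv), CH2Cl2, −78 °C; aq. potassium sodium tartrate
Reagents that add atoms: none
Why: Aluminium hydride 1,2-reduction of the conjugated ester gives the allylic alcohol without touching the diene, the two tertiary hydroxyls only consuming extra hydride as aluminium alkoxides that the work-up frees again.

Step 13
Reactants: 18 (1R,2R)-1-[(1E,3E)-5-hydroxy-3-methylpenta-1,3-dien-1-yl]-2,6,6-trimethylcyclohexane-1,2-diol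
Product: 19 (2E,4E)-5-[(1R,2R)-1,2-dihydroxy-2,6,6-trimethylcyclohexyl]-3-methylpenta-2,4-dienal
Conditions: MnO2, CH2Cl2, 23 °C
Reagents that add atoms: none
Why: MnO2 oxidation is selective for the primary allylic alcohol; the tertiary hydroxyls cannot be oxidised and the neutral medium should not ionise the allylic C6′–OH.

Step 14
Reactants: 19 (2E,4E)-5-[(1R,2R)-1,2-dihydroxy-2,6,6-trimethylcyclohexyl]-3-methylpenta-2,4-dienal
Product: 20 (1R,2R)-1-[(1E,3E,5E)-6-iodo-3-methylhexa-1,3,5-trien-1-yl]-2,6,6-trimethylcyclohexane-1,2-diol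
Conditions: CrCl2 (8 equiv), CHI3 (3 equiv), THF, 0 °C, dark
Reagents that add atoms: iodoform, IC(I)I
Why: Takai iodoolefination tolerates free hydroxyl groups and should turn the C11′ aldehyde into the E-configured C11′=C12′ vinyl iodide under non-basic conditions.

Step 15
Reactants: 20 (1R,2R)-1-[(1E,3E,5E)-6-iodo-3-methylhexa-1,3,5-trien-1-yl]-2,6,6-trimethylcyclohexane-1,2-diol
Product: 21 (1R,2R)-2,6,6-trimethyl-1-[(1E,3E,5E)-3-methylocta-1,3,5-trien-7-yn-1-yl]cyclohexane-1,2-diol
Conditions: HC≡CMgBr (4 equiv), ZnBr2 (4 equiv), THF, 0 °C; then 20, Pd(PPh3)4 (5 mol%), 23 °C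
Reagents that add atoms: ethynylmagnesium bromide, C#C[Mg]Br
Why: Negishi alkynylation forms C12′–C13′ with retention of the C11′=C12′ geometry, the weakly basic alkynylzinc being used in excess because the two tertiary hydroxyls may consume part of it as zinc alkoxides that the work-up frees again.

Step 16
Reactants: 9 tert-butyldimethyl{[(1R)-3,5,5-trimethyl-4-[(3E,5E)-3-methylocta-3,5-diene-1,7-diyn-1-yl]cyclohex-3-en-1-yl]oxy}silane; 22 (E)-1-bromo-2-iodoethene; 21 (1R,2R)-2,6,6-trimethyl-1-[(1E,3E,5E)-3-methylocta-1,3,5-trien-7-yn-1-yl]cyclohexane-1,2-diol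
Product: 26 3-O-tert-butyldimethylsilyl ether of the target, via left alkenylalane 23 (not isolated), via left bromotetraenyne 24 (not isolated), via right alkenylalane 25 (not isolated)
Conditions: 9, Me3Al (2 equiv), Cp2ZrCl2 (25 mol%), (CH2Cl)2, 23 °C, then evaporate, THF; 22 (1.05 equiv), Pd2(dba)3 (2.5 mol%), P(2-furyl)3 (10 mol%), ZnCl2 (co-catalyst), DMF, 23 °C; then 21 treated separately with Me3Al (4.5 equiv), Cp2ZrCl2 (25 mol%), (CH2Cl)2, 0 → 23 °C, evaporated, in THF, ZnCl2, 23 °C, dark; aq. potassium sodium tartrate, 0 °C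
Reagents that add atoms: trimethylaluminium, C[Al](C)C
Why: Each terminal alkyne undergoes zirconium-catalysed syn methylalumination, which puts CH3 on the internal carbon (C13, C13′) and AlMe2 on the terminal carbon (C14, C14′); the alkenyl groups then pass from aluminium through zinc to palladium, and zerovalent palladium inserts first into the C–I bond of 22 (23 gives bromide 24) and only afterwards into the C–Br bond of 24 (coupling with 25), each reductive elimination retaining alkene geometry. The closest known reaction type is the Negishi alkenyl–alkenyl coupling of carboalumination-derived alkenylalanes with a 1,2-dihaloethene, an established way to assemble all-E polyene and carotenoid chains. No ring is closed and no stereocentre is formed: the 13E and 13′E geometries follow from the syn addition and the 15E geometry is carried in from 22. The step needs cross-coupling instead of homodimer formation, which the much faster oxidative addition into C–I than into C–Br secures because 24 is complete before 25 is introduced, and it needs alkyne chemoselectivity, which holds because the internal C7≡C8 bond is disubstituted and screened by the C5=C6 ring alkene, the C1 gem-dimethyl group and the C9 methyl. The two tertiary hydroxyls of 21 are converted by the extra Me3Al into aluminium alkoxides in the same operation, which protects the alkenyl–aluminium bond from protonolysis, and the silyl ether of 9 is inert. Free Me3Al is stripped before each coupling so that methyl transfer does not compete, and the cold, non-acidic work-up spares the allylic tertiary diol.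

Step 17
Reactants: 26 3-O-tert-butyldimethylsilyl ether of the target
Product: 27 (3R,5′R,6′R)-7,8-didehydro-5′,6′-dihydro-β,β-carotene-3,5′,6′-triol (target)
Conditions: Bu4NF, AcOH, THF, 23 °C, dark; crystallisation
Reagents that add atoms: none
Why: Fluoride-mediated desilylation, buffered with acetic acid to keep the medium non-basic, frees the C3 hydroxyl without affecting the polyene, the C7≡C8 alkyne or the tertiary diol, and crystallisation in the dark should deliver the all-E triol.

Compound list
1 | (4R,6R)-4-hydroxy-2,2,6-trimethylcyclohexan-1-one (actinol) | O=C1C(C)(C)C[C@H](O)C[C@H]1C | starting material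
2 | (4R,6R)-4-[tert-butyl(dimethyl)silyl]oxy-2,2,6-trimethylcyclohexan-1-one | O=C1C(C)(C)C[C@H](O[Si](C)(C)C(C)(C)C)C[C@H]1C | intermediate
3 | lithium (4R)-4-[tert-butyl(dimethyl)silyl]oxy-2,6,6-trimethylcyclohex-1-en-1-olate (lithium enolate, not isolated) | CC1=C(O[Li])C(C)(C)C[C@H](O[Si](C)(C)C(C)(C)C)C1 | intermediate
4 | (4R)-4-[tert-butyl(dimethyl)silyl]oxy-2,6,6-trimethylcyclohex-1-en-1-yl trifluoromethanesulfonate | CC1=C(OS(=O)(=O)C(F)(F)F)C(C)(C)C[C@H](O[Si](C)(C)C(C)(C)C)C1 | intermediate
5 | (2E)-3-methylpent-2-en-4-yn-1-ol | C#C/C(C)=C/CO | starting material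
6 | (2E)-5-[(4R)-4-[tert-butyl(dimethyl)silyl]oxy-2,6,6-trimethylcyclohex-1-en-1-yl]-3-methylpent-2-en-4-yn-1-ol | CC1=C(C#C/C(C)=C/CO)C(C)(C)C[C@H](O[Si](C)(C)C(C)(C)C)C1 | intermediate
7 | (2E)-5-[(4R)-4-[tert-butyl(dimethyl)silyl]oxy-2,6,6-trimethylcyclohex-1-en-1-yl]-3-methylpent-2-en-4-ynal | CC1=C(C#C/C(C)=C/C=O)C(C)(C)C[C@H](O[Si](C)(C)C(C)(C)C)C1 | intermediate
8 | tert-butyl{[(1R)-4-[(3E,5E)-6-iodo-3-methylhexa-3,5-dien-1-yn-1-yl]-3,5,5-trimethylcyclohex-3-en-1-yl]oxy}dimethylsilane | CC1=C(C#C/C(C)=C/C=C/I)C(C)(C)C[C@H](O[Si](C)(C)C(C)(C)C)C1 | intermediate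
9 | tert-butyldimethyl{[(1R)-3,5,5-trimethyl-4-[(3E,5E)-3-methylocta-3,5-diene-1,7-diyn-1-yl]cyclohex-3-en-1-yl]oxy}silane (left dienediyne, C1 to C14) | CC1=C(C#C/C(C)=C/C=C/C#C)C(C)(C)C[C@H](O[Si](C)(C)C(C)(C)C)C1 | intermediate
10 | β-cyclocitral (2,6,6-trimethylcyclohex-1-ene-1-carbaldehyde) | CC1=C(C=O)C(C)(C)CCC1 | starting material
11 | β-cyclogeraniol ((2,6,6-trimethylcyclohex-1-en-1-yl)methanol) | CC1=C(CO)C(C)(C)CCC1 | intermediate
12 | [(1S,6S)-2,2,6-trimethyl-7-oxabicyclo[4.1.0]heptan-1-yl]methanol | OC[C@]12O[C@@]1(C)CCCC2(C)C | intermediate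
13 | (1S,2R)-1-(hydroxymethyl)-2,6,6-trimethylcyclohexane-1,2-diol | OC[C@@]1(O)C(C)(C)CCC[C@@]1(C)O | intermediate
14 | (1R,2R)-1,2-dihydroxy-2,6,6-trimethylcyclohexane-1-carbaldehyde | O=C[C@@]1(O)C(C)(C)CCC[C@@]1(C)O | intermediate
15 | triethyl 3-methyl-4-phosphonocrotonate (ethyl (2E)-4-(diethoxyphosphoryl)-3-methylbut-2-enoate) | CCOC(=O)/C=C(C)/CP(=O)(OCC)OCC | starting material
16 | lithium salt of the carbanion of 15 (lithiated phosphonate, not isolated) | [Li+].CCOC(=O)/C=C(C)/[CH-]P(=O)(OCC)OCC | intermediate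
17 | ethyl (2E,4E)-5-[(1R,2R)-1,2-dihydroxy-2,6,6-trimethylcyclohexyl]-3-methylpenta-2,4-dienoate | CCOC(=O)/C=C(C)/C=C/[C@@]1(O)C(C)(C)CCC[C@@]1(C)O | intermediate
18 | (1R,2R)-1-[(1E,3E)-5-hydroxy-3-methylpenta-1,3-dien-1-yl]-2,6,6-trimethylcyclohexane-1,2-diol | OC/C=C(C)/C=C/[C@@]1(O)C(C)(C)CCC[C@@]1(C)O | intermediate
19 | (2E,4E)-5-[(1R,2R)-1,2-dihydroxy-2,6,6-trimethylcyclohexyl]-3-methylpenta-2,4-dienal | O=C/C=C(C)/C=C/[C@@]1(O)C(C)(C)CCC[C@@]1(C)O | intermediate
20 | (1R,2R)-1-[(1E,3E,5E)-6-iodo-3-methylhexa-1,3,5-trien-1-yl]-2,6,6-trimethylcyclohexane-1,2-diol | I/C=C/C=C(C)/C=C/[C@@]1(O)C(C)(C)CCC[C@@]1(C)O | intermediate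
21 | (1R,2R)-2,6,6-trimethyl-1-[(1E,3E,5E)-3-methylocta-1,3,5-trien-7-yn-1-yl]cyclohexane-1,2-diol (right trienyne diol, C14′ to C1′) | C#C/C=C/C=C(C)/C=C/[C@@]1(O)C(C)(C)CCC[C@@]1(C)O | intermediate
22 | (E)-1-bromo-2-iodoethene | Br/C=C/I | starting material
23 | left alkenylalane: dimethylalane carrying at C14 the methylaluminated chain of 9 (not isolated) | CC1=C(C#C/C(C)=C/C=C/C(C)=C/[Al](C)C)C(C)(C)C[C@H](O[Si](C)(C)C(C)(C)C)C1 | intermediate
24 | left bromotetraenyne: {[(1R)-4-[(3E,5E,7E,9E)-10-bromo-3,7-dimethyldeca-3,5,7,9-tetraen-1-yn-1-yl]-3,5,5-trimethylcyclohex-3-en-1-yl]oxy}(tert-butyl)dimethylsilane (not isolated) | CC1=C(C#C/C(C)=C/C=C/C(C)=C/C=C/Br)C(C)(C)C[C@H](O[Si](C)(C)C(C)(C)C)C1 | intermediate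
25 | right alkenylalane: C14′ dimethylalane of methylaluminated 21 with both hydroxyls as dimethylaluminium alkoxides (not isolated) | C[Al](C)/C=C(C)/C=C/C=C(C)/C=C/[C@@]1(O[Al](C)C)C(C)(C)CCC[C@@]1(C)O[Al](C)C | intermediate
26 | 3-O-tert-butyldimethylsilyl ether of the target | CC1=C(C#C/C(C)=C/C=C/C(C)=C/C=C/C=C(C)/C=C/C=C(C)/C=C/[C@@]2(O)C(C)(C)CCC[C@@]2(C)O)C(C)(C)C[C@H](O[Si](C)(C)C(C)(C)C)C1 | intermediate
27 | (3R,5′R,6′R)-7,8-didehydro-5′,6′-dihydro-β,β-carotene-3,5′,6′-triol | CC1=C(C#C/C(C)=C/C=C/C(C)=C/C=C/C=C(C)/C=C/C=C(C)/C=C/[C@@]2(O)C(C)(C)CCC[C@@]2(C)O)C(C)(C)C[C@H](O)C1 | target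

Total step count: 17. Longest linear sequence: 11 steps (steps 7 to 17, from β-cyclocitral); the left fragment takes 6 steps (steps 1 to 6) before it joins in step 16.

Steps most likely to fail

Step 16. The Lewis-acidic methylalumination medium may ionise the aluminium alkoxide at the allylic C6′ position, leading to dehydration or pinacol-type ring contraction. The conjugated enynes may also undergo C–H metalation in place of carbometalation, and incomplete discrimination between the two halogens would give symmetrical dimers. The fallback abandons the carbometalation and builds the chain by the classical double Wittig condensation on the C10 dialdehyde; it sets out from 6 and 18 and comes back to the route at 26. Alcohol 6 would be converted with PPh3·HBr in CH2Cl2 into the left phosphonium bromide F1. Its ylide (NaOMe, CH2Cl2/MeOH) would be condensed with an excess of commercial (2E,4E,6E)-2,7-dimethylocta-2,4,6-trienedial to give the C25 pentaenynal F2. Triol 18 would be converted in the same way, at 0 °C, into the right phosphonium bromide F3. Wittig reaction of the ylide of F3 with F2, followed by thermal Z-to-E equilibration, would give 26.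

Step 11. Base may trigger α-ketol rearrangement of the α-hydroxy aldehyde, or addition to the very hindered carbonyl may be too slow, and the delocalised anion may give incomplete 9′E control. The fallback replaces the basic olefination by a chromium-mediated one followed by cross-coupling; it sets out from 14 and comes back at 17. Takai iodoolefination of 14 (CrCl2, CHI3, THF) would give the vinyl iodide F4. Stille coupling of F4 with ethyl (2E)-3-(tributylstannyl)but-2-enoate (Pd2(dba)3, AsPh3, NMP) would form the C8′–C9′ bond and give the dienoate 17 with both alkene geometries fixed by the partners.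

Step 9. Water may enter at C6′ in competition with C5′, which would give the enantiomeric trans-diol and erode enantiomeric purity, and the cationic character of the opening may divert material into elimination or ring contraction. The fallback opens the ring under base through a Payne rearrangement; it sets out from 11 and comes back at 13. Sharpless epoxidation of 11 with D-(−)-diethyl tartrate would give the enantiomeric epoxy alcohol F5. Aqueous NaOH in tBuOH at 70–80 °C would then rearrange F5, with inversion at C6′, to the spiro-epoxide F6, which hydroxide opens at its CH2 terminus to give 13 with the same configuration as in the main route.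

Further compounds
F1 | step 16 | {(2E)-5-[(4R)-4-[tert-butyl(dimethyl)silyl]oxy-2,6,6-trimethylcyclohex-1-en-1-yl]-3-methylpent-2-en-4-yn-1-yl}triphenylphosphonium bromide | CC1=C(C#C/C(C)=C/C[P+](c2ccccc2)(c2ccccc2)c2ccccc2)C(C)(C)C[C@H](O[Si](C)(C)C(C)(C)C)C1.[Br-]
F2 | step 16 | (2E,4E,6E,8E,10E)-13-[(4R)-4-[tert-butyl(dimethyl)silyl]oxy-2,6,6-trimethylcyclohex-1-en-1-yl]-2,7,11-trimethyltrideca-2,4,6,8,10-pentaen-12-ynal | CC1=C(C#C/C(C)=C/C=C/C(C)=C/C=C/C=C(C)/C=O)C(C)(C)C[C@H](O[Si](C)(C)C(C)(C)C)C1
F3 | step 16 | {(2E,4E)-5-[(1R,2R)-1,2-dihydroxy-2,6,6-trimethylcyclohexyl]-3-methylpenta-2,4-dien-1-yl}triphenylphosphonium bromide | [Br-].c1ccccc1[P+](c1ccccc1)(c1ccccc1)C/C=C(C)/C=C/[C@@]1(O)C(C)(C)CCC[C@@]1(C)O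
F4 | step 11 | (1R,2R)-1-[(E)-2-iodoethenyl]-2,6,6-trimethylcyclohexane-1,2-diol | I/C=C/[C@@]1(O)C(C)(C)CCC[C@@]1(C)O
F5 | step 9 | [(1R,6R)-2,2,6-trimethyl-7-oxabicyclo[4.1.0]heptan-1-yl]methanol | OC[C@@]12O[C@]1(C)CCCC2(C)C
F6 | step 9 | (3S,4R)-4,8,8-trimethyl-1-oxaspiro[2.5]octan-4-ol | O1C[C@]12C(C)(C)CCC[C@@]2(C)O
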